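**Retrosynthetic overview**
- The target, 5,6,4'-trihydroxy-7,2',5'-trimethoxyflavone, comes from a protected flavone by chelation-directed cleavage of the 5-OMe and then hydrogenolysis of the benzyl ethers at O-6 and O-4'.
- Ring C (the pyranone) is the only ring formed. It closes at O1–C2 by oxidative cyclisation of a 2'-hydroxychalcone.
- The chalcone comes from a Claisen–Schmidt aldol condensation, which forms the Cα–Cβ bond between a ring A acetophenone and a ring B benzaldehyde.
- The ring A acetophenone comes from syringaldehyde by Dakin oxidation, C-acetylation and selective O-benzylation.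
- The ring B aldehyde comes from 2,5-dimethoxybenzaldehyde by Baeyer–Villiger oxidation, O-benzylation and Vilsmeier–Haack formylation.

Assumption: the target SMILES contains no stereocentre and no stereogenic double bond, so the compound is achiral and no enantiocontrol is needed.

**Step 1**
Reactants: 1 2,5-dimethoxybenzaldehyde
Product: 3 2,5-dimethoxyphenol, via 2,5-dimethoxyphenyl formate 2 (not isolated)
Conditions: mCPBA (1.3 equiv), CH2Cl2, 0 °C to reflux, 6 h; then 2 M NaOH, MeOH, rt, 1 h; 2 M HCl work-up
Reagents that add atoms: mCPBA, O=C(OO)c1cccc(Cl)c1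
Why: In this Baeyer–Villiger oxidation the electron-rich aryl group migrates in preference to hydride, the formate is saponified at once, and no stereocentre is formed.

**Step 2**
Reactants: 3 2,5-dimethoxyphenol
Product: 4 2-(benzyloxy)-1,4-dimethoxybenzene
Conditions: BnBr (1.1 equiv), K2CO3 (1.5 equiv), acetone, reflux, 8 h
Reagents that add atoms: benzyl bromide, BrCc1ccccc1
Why: This is a Williamson ether synthesis (SN2 of the phenoxide on benzyl bromide) at the only OH group, and no stereocentre is formed.

**Step 3**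
Reactants: 4 2-(benzyloxy)-1,4-dimethoxybenzene
Product: 6 4-(benzyloxy)-2,5-dimethoxybenzaldehyde, via aryliminium chloride 5 (not isolated)
Conditions: POCl3 (1.5 equiv), DMF, 0 °C to 80 °C, 3 h; then ice-water, rt
Reagents that add atoms: DMF, CN(C)C=O; water, O
Why: Vilsmeier–Haack formylation attacks the position para to OBn and ortho to OMe, which is the most activated and least hindered site (the same selectivity as 1,2,4-trimethoxybenzene), and benzyl ethers tolerate the reagent.

**Step 4**
Reactants: 7 syringaldehyde (4-hydroxy-3,5-dimethoxybenzaldehyde)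
Product: 9 2,6-dimethoxybenzene-1,4-diol, via 4-hydroxy-3,5-dimethoxyphenyl formate 8 (not isolated)
Conditions: 30% H2O2 (1.2 equiv), 1 M NaOH (1.1 equiv), N2, 0 °C to 40 °C, 2 h; 2 M HCl work-up
Reagents that add atoms: hydrogen peroxide, OO
Why: In this Dakin oxidation hydroperoxide adds to the aldehyde of the para-phenoxide, the aryl group migrates to oxygen, the formate hydrolyses in situ, and no stereocentre is formed.

**Step 5**
Reactants: 9 2,6-dimethoxybenzene-1,4-diol
Product: 11 1-(3,6-dihydroxy-2,4-dimethoxyphenyl)ethan-1-one, via difluoroboron chelate 10 (not isolated)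
Conditions: AcOH, BF3·OEt2 (3 equiv), N2, 85 °C, 3 h; then H2O, 60 °C, 30 min
Reagents that add atoms: acetic acid, CC(=O)O
Why: In this Friedel–Crafts C-acetylation (any aryl acetate formed transfers by a Fries-type shift) the two free ring positions are equivalent by symmetry and activated by three oxygens, and the chelate blocks a second acylation.

**Step 6**
Reactants: 11 1-(3,6-dihydroxy-2,4-dimethoxyphenyl)ethan-1-one
Product: 12 1-[3-(benzyloxy)-6-hydroxy-2,4-dimethoxyphenyl]ethan-1-one
Conditions: BnBr (1.05 equiv), K2CO3 (1.2 equiv), acetone, N2, reflux, 6 h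
Reagents that add atoms: benzyl bromide, BrCc1ccccc1
Why: This Williamson etherification is chemoselective because the OH ortho to the acetyl group is held in a strong hydrogen bond to the carbonyl, so one equivalent of BnBr with a weak base alkylates only the OH between the two methoxy groups.

**Step 7 (key C–C bond)**
Reactants: 12 1-[3-(benzyloxy)-6-hydroxy-2,4-dimethoxyphenyl]ethan-1-one; 6 4-(benzyloxy)-2,5-dimethoxybenzaldehyde
Product: 14 (E)-3-[4-(benzyloxy)-2,5-dimethoxyphenyl]-1-[3-(benzyloxy)-6-hydroxy-2,4-dimethoxyphenyl]prop-2-en-1-one, via aldol adduct 13 (not isolated)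
Conditions: 50% aq KOH (10 equiv), EtOH, N2, rt, 48 h; then 2 M HCl, 0 °C
Reagents that add atoms: none
Why: In this Claisen–Schmidt crossed aldol condensation only the methyl ketone can enolise and only the aldehyde can accept, and E1cB dehydration erases the racemic carbinol centre of 13 to give the E-enone under thermodynamic control.

**Step 8**
Reactants: 14 the (E)-2'-hydroxychalcone
Product: 16 6-(benzyloxy)-2-[4-(benzyloxy)-2,5-dimethoxyphenyl]-5,7-dimethoxy-4H-chromen-4-one, via flavanone 15 (not isolated)
Conditions: I2 (10 mol%), DMSO, 120 °C, 3 h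
Reagents that add atoms: none
Why: In this iodine-catalysed oxidative cyclisation the single free phenol closes ring C by intramolecular oxa-Michael addition (so only the 5,6,7-pattern can form), and dehydrogenation of C2–C3 with DMSO as terminal oxidant erases the racemic C-2 centre of 15.

**Step 9**
Reactants: 16 the 5,7,2',5'-tetramethoxy-6,4'-bis(benzyloxy)flavone
Product: 18 6-(benzyloxy)-2-[4-(benzyloxy)-2,5-dimethoxyphenyl]-5-hydroxy-7-methoxy-4H-chromen-4-one, via dichloroboron chelate 17 (not isolated)
Conditions: BCl3 (1 M in CH2Cl2, 1.5 equiv), CH2Cl2, −78 °C to 0 °C, 2 h; then 1 M HCl, THF, rt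
Reagents that add atoms: none
Why: In this chelation-directed Lewis acid ether cleavage BCl3 bridges the pyranone carbonyl and the peri 5-OMe in a six-membered chelate, chloride removes that methyl by SN2, and the unchelated methyl and benzyl ethers survive limited reagent at or below 0 °C without Wessely–Moser isomerisation.

**Step 10**
Reactants: 18 the 5-hydroxy-6,4'-bis(benzyloxy)flavone
Product: 19 5,6-dihydroxy-2-(4-hydroxy-2,5-dimethoxyphenyl)-7-methoxy-4H-chromen-4-one
Conditions: H2 (1 atm), Pd/C (10 wt% Pd), THF–MeOH 1:1, rt, 4 h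
Reagents that add atoms: none
Why: Catalytic hydrogenolysis cleaves both benzylic C–O bonds, the flavone C2=C3 bond and the aryl methyl ethers are inert at 1 atm and rt, and the neutral reducing medium protects the oxidation-prone 5,6-diol of the achiral target.

**Compound list**
1 | 2,5-dimethoxybenzaldehyde | COc1ccc(OC)c(C=O)c1 | starting material
2 | 2,5-dimethoxyphenyl formate (not isolated) | COc1ccc(OC)c(OC=O)c1 | intermediate
3 | 2,5-dimethoxyphenol | COc1ccc(OC)c(O)c1 | intermediate
4 | 2-(benzyloxy)-1,4-dimethoxybenzene | COc1ccc(OC)c(OCc2ccccc2)c1 | intermediate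
5 | [4-(benzyloxy)-2,5-dimethoxyphenyl]methylidene(dimethyl)iminium chloride (not isolated) | COc1cc(OCc2ccccc2)c(OC)cc1C=[N+](C)C.[Cl-] | intermediate
6 | 4-(benzyloxy)-2,5-dimethoxybenzaldehyde | COc1cc(OCc2ccccc2)c(OC)cc1C=O | intermediate
7 | syringaldehyde (4-hydroxy-3,5-dimethoxybenzaldehyde) | COc1cc(C=O)cc(OC)c1O | starting material
8 | 4-hydroxy-3,5-dimethoxyphenyl formate (not isolated) | COc1cc(OC=O)cc(OC)c1O | intermediate
9 | 2,6-dimethoxybenzene-1,4-diol | COc1cc(O)cc(OC)c1O | intermediate
10 | O-difluoroboryl chelate of 11, with BF2 on the oxygen ortho to the acetyl group (not isolated) | CC(=O)c1c(OB(F)F)cc(OC)c(O)c1OC | intermediate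
11 | 1-(3,6-dihydroxy-2,4-dimethoxyphenyl)ethan-1-one | CC(=O)c1c(O)cc(OC)c(O)c1OC | intermediate
12 | 1-[3-(benzyloxy)-6-hydroxy-2,4-dimethoxyphenyl]ethan-1-one | CC(=O)c1c(O)cc(OC)c(OCc2ccccc2)c1OC | intermediate
13 | racemic 3-[4-(benzyloxy)-2,5-dimethoxyphenyl]-1-[3-(benzyloxy)-6-hydroxy-2,4-dimethoxyphenyl]-3-hydroxypropan-1-one (not isolated) | COc1cc(O)c(C(=O)CC(O)c2cc(OC)c(OCc3ccccc3)cc2OC)c(OC)c1OCc1ccccc1 | intermediate
14 | (E)-3-[4-(benzyloxy)-2,5-dimethoxyphenyl]-1-[3-(benzyloxy)-6-hydroxy-2,4-dimethoxyphenyl]prop-2-en-1-one | COc1cc(O)c(C(=O)/C=C/c2cc(OC)c(OCc3ccccc3)cc2OC)c(OC)c1OCc1ccccc1 | intermediate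
15 | racemic 6-(benzyloxy)-2-[4-(benzyloxy)-2,5-dimethoxyphenyl]-5,7-dimethoxychroman-4-one (not isolated) | COc1cc2OC(c3cc(OC)c(OCc4ccccc4)cc3OC)CC(=O)c2c(OC)c1OCc1ccccc1 | intermediate
16 | 6-(benzyloxy)-2-[4-(benzyloxy)-2,5-dimethoxyphenyl]-5,7-dimethoxy-4H-chromen-4-one | COc1cc2oc(-c3cc(OC)c(OCc4ccccc4)cc3OC)cc(=O)c2c(OC)c1OCc1ccccc1 | intermediate
17 | 5-O-dichloroboryl chelate of 18 (not isolated) | COc1cc2oc(-c3cc(OC)c(OCc4ccccc4)cc3OC)cc(=O)c2c(OB(Cl)Cl)c1OCc1ccccc1 | intermediate
18 | 6-(benzyloxy)-2-[4-(benzyloxy)-2,5-dimethoxyphenyl]-5-hydroxy-7-methoxy-4H-chromen-4-one | COc1cc2oc(-c3cc(OC)c(OCc4ccccc4)cc3OC)cc(=O)c2c(O)c1OCc1ccccc1 | intermediate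
19 | 5,6-dihydroxy-2-(4-hydroxy-2,5-dimethoxyphenyl)-7-methoxy-4H-chromen-4-one (achiral) | COc1cc(-c2cc(=O)c3c(O)c(O)c(OC)cc3o2)c(OC)cc1O | target

**Totals**
Total step count: 10.
Longest linear sequence: 7 steps. Both branches are equal in length (steps 4, 5, 6, 7, 8, 9, 10 or steps 1, 2, 3, 7, 8, 9, 10).

**Three steps most likely to fail**

Step 5 (C-acetylation of the air-sensitive hydroquinone). The risks are O-acetylation without transfer to carbon, and oxidation to the quinone. The fallback sets out from 9 and uses a nitrile electrophile that cannot O-acylate. A Houben–Hoesch reaction with acetonitrile, ZnCl2 and dry HCl gas in Et2O at 0 °C precipitates 1-(3,6-dihydroxy-2,4-dimethoxyphenyl)ethan-1-iminium chloride F1. This salt is filtered off and boiled in water, which hydrolyses it to the ketone and rejoins the route at 11.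

Step 8 (I2/DMSO oxidative cyclisation). The risks are benzyl ether loss caused by HI, iodination of the very electron-rich rings, and stalling at the flavanone. Partial loss of the 5-methyl group would be harmless, because it gives 18 directly. The fallback sets out from 6 and 12 and builds ring C at the diketone oxidation level, so no oxidant is needed.
- Pinnick oxidation of 6 (NaClO2, NaH2PO4, 2-methyl-2-butene, t-BuOH–H2O) gives 4-(benzyloxy)-2,5-dimethoxybenzoic acid F2.
- Oxalyl chloride with catalytic DMF in CH2Cl2 converts it into 4-(benzyloxy)-2,5-dimethoxybenzoyl chloride F3.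
- The lithium dianion of 12 (LiN(SiMe3)2, 3.2 equiv, THF, −78 °C) is C-acylated by F3 in an intermolecular Claisen-type condensation. This gives 1-[4-(benzyloxy)-2,5-dimethoxyphenyl]-3-[3-(benzyloxy)-6-hydroxy-2,4-dimethoxyphenyl]propane-1,3-dione F4.
- Catalytic p-TsOH in toluene at 90 °C cyclodehydrates F4 and rejoins the route at 16.

Step 9 (selective 5-O-demethylation next to a benzyl ether). The risks are partial debenzylation at O-6 and attack on the 7-OMe. Debenzylated material still converges on 19 in step 10. The fallback sets out from 16 and reverses the order of deprotection.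
- Hydrogenolysis (H2, Pd/C, THF–MeOH, rt) first gives 6-hydroxy-2-(4-hydroxy-2,5-dimethoxyphenyl)-5,7-dimethoxy-4H-chromen-4-one F5.
- AlCl3 in MeCN at 60 °C followed by warm dilute HCl then removes only the 5-methyl group. The aluminium is held between O-5, the carbonyl and O-6, and the reaction is stopped before the slower 7-OMe cleavage. This rejoins the route at 19.

**Further compounds**
F1 | step 5 | 1-(3,6-dihydroxy-2,4-dimethoxyphenyl)ethan-1-iminium chloride | CC(=[NH2+])c1c(O)cc(OC)c(O)c1OC.[Cl-]
F2 | step 8 | 4-(benzyloxy)-2,5-dimethoxybenzoic acid | COc1cc(OCc2ccccc2)c(OC)cc1C(=O)O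
F3 | step 8 | 4-(benzyloxy)-2,5-dimethoxybenzoyl chloride | COc1cc(OCc2ccccc2)c(OC)cc1C(=O)Cl
F4 | step 8 | 1-[4-(benzyloxy)-2,5-dimethoxyphenyl]-3-[3-(benzyloxy)-6-hydroxy-2,4-dimethoxyphenyl]propane-1,3-dione | COc1cc(O)c(C(=O)CC(=O)c2cc(OC)c(OCc3ccccc3)cc2OC)c(OC)c1OCc1ccccc1
F5 | step 9 | 6-hydroxy-2-(4-hydroxy-2,5-dimethoxyphenyl)-5,7-dimethoxy-4H-chromen-4-one | COc1cc2oc(-c3cc(OC)c(O)cc3OC)cc(=O)c2c(OC)c1O
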